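I read this flask at 1.0 h, and I want to know what stands in it then.

substrate 0.098 M; free catalyst 49 µM; time 1.0 h

    catalyst intermediate → free catalyst + target (k1 = 2500 min⁻¹)
    2 substrate → homo dimer (k2 = 1.4 L mol⁻¹ min⁻¹)
    substrate + free catalyst → catalyst intermediate (k3 = 5900 L mol⁻¹ min⁻¹)
    target ⇌ isomer of the product (K4 = 0.38, k4 = 0.062 min⁻¹)

1. why nothing more happens at 1.0 h, or that something still does (all of the substrate has reacted / forward and back rates have come level / no working catalyst is left / it is still moving)
2. share of the substrate used up at 1.0 h
3. target at 1.0 h, in percent of the substrate charged
4. isomer of the product at 1.0 h, in percent of the substrate charged

- percent here means substrate units held: one homo dimer counts as two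
- for a step with 2 of a species take k times the square, and two of it per event
- the reaction counts as stopped when no species that holds the substrate changes by six tenths of a point or more over the second half of the time
- run time (flask): 1.0 h

I count half-lives first. With the catalyst at its charge, substrate has a half-life of 2.40 min (pseudo-first-order), and target and isomer of the product relax together with 3.08 min. The time holds 25.0 of the first and 19.5 of the second. So the catalyst step by itself leaves a fraction 2.93 × 10⁻⁸ of the substrate, and I expect a flask that has stopped for want of substrate, with target and isomer at their equilibrium ratio.

What remains is how the substrate divides between the catalyst and homo dimer, and I reach that by two ways. Let x be the rate of loss to homo dimer over the rate of loss to the catalyst at the charge, 0.949. With the catalyst free, that ratio falls in step with [substrate].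

The first way keeps the catalyst free and integrates, giving the logarithm of one plus x, over x: 70.3%.

The second way reads the momentary share, the catalyst's part of the substrate loss at that moment, at the charge, midway and at the end, and weights these by Simpson's rule. It also counts the catalyst held as intermediate, so that at the charge 81.2% is free. The momentary share is 46.1% at the charge, 65.4% midway, and whole at the end, and the rule gives the catalyst share, the fraction of the charge that goes through the catalyst rather than into homo dimer, 67.9%.

The two part by 2.4 percentage points. Simpson's rule is not the cheat: with free catalyst it returns 70.4%. The first way cheats by ignoring the early intermediate, though free catalyst is the resting state. I commit to the second: target 49.2% and isomer of the product 18.7%.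

The forecast gives all of the substrate has reacted, conversion 100%, target 49.2% and isomer of the product 18.7%, holding that “the catalytic one wins as substrate falls”.

The simulation gives all of the substrate has reacted, conversion 100%, target 49.2% and isomer of the product 18.7%, with 67.9% of the substrate through the catalyst step.

Isomer of the product stands at 18.7% in this flask because it returns to target; with that return taken away, this flask reads 65.8% of isomer of the product. In the neighbour flask with 0.17 M of substrate, x is 1.65, and the same rule gives a catalyst share of 55.2%, which is 0.813 of this flask's share, hence target 40.0%. That neighbour flask holds target 39.8%, isomer of the product 15.1% and homo dimer 45.1%.

Its constants are those of an exercise; no experiment stands behind them.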